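**Retrosynthetic overview**
- The C18 angelate is put on last (angelic acid). C13 is set by hydroxyl-directed hydrogenation of an E allylic alcohol, whose C14–C15 unit comes from a Horner–Wadsworth–Emmons reaction on a C13 methyl ketone.
- Feature on which the strategy rests: in ring A, C4 is quaternary and carries the equatorial C18 oxymethyl with no oxygen at C3; in ring B, C8 carries an equatorial tertiary OH next to the C9 side chain. An oxirane spanning C4–C18 can therefore start, and the C13 ketone oxygen can end, one cation–olefin cascade.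
- Key disconnection: C4–C5, C10–C9 and C8–O. Ring A closes first, then ring B, then a temporary dihydropyran that holds the C8 oxygen and is opened later by hydrolysis.
- The acyclic (S)-epoxy dienone is joined at C1–C2 from an allylic bromide made from (E)-geranylacetone and a Grignard reagent made from (S)-citramalic acid (C2–C4, C18, C19).

Key step: step 12

Remark: hydroxy ketone 16 is drawn in its open form; it equilibrates with the cyclic C13 hemiketal, and step 14 draws on the open form.

Step 1
Reactants: 1 (E)-geranylacetone
Product: 2 (E)-geranylacetone ethylene ketal, 2-[(3E)-4,8-dimethylnona-3,7-dien-1-yl]-2-methyl-1,3-dioxolane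
Conditions: ethylene glycol, PPTS (cat.), benzene, reflux, Dean–Stark trap
Reagents that add atoms: ethylene glycol OCCO
Why: Acid-catalysed ketalization with azeotropic removal of water masks the ketone for the oxidation, bromination and Grignard steps, and the mild pyridinium acid leaves both trisubstituted alkenes alone.

Step 2
Reactants: 2 (E)-geranylacetone ethylene ketal
Product: 3 (2E,6E)-2,6-dimethyl-9-(2-methyl-1,3-dioxolan-2-yl)nona-2,6-dien-1-ol
Conditions: SeO2 (cat.), t-BuOOH, salicylic acid (cat.), CH2Cl2, 0 °C to rt
Reagents that add atoms: tert-butyl hydroperoxide CC(C)(C)OO (oxygen relayed by the SeO2 catalyst O=[Se]=O)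
Why: Catalytic SeO2 allylic oxidation (ene reaction followed by [2,3]-sigmatropic shift) attacks the more electron-rich terminal alkene at its E methyl group, so the new CH2OH (future C1) is trans to the chain.

Step 3
Reactants: 3 (2E,6E)-2,6-dimethyl-9-(2-methyl-1,3-dioxolan-2-yl)nona-2,6-dien-1-ol
Product: 4 (2E,6E)-1-bromo-2,6-dimethyl-9-(2-methyl-1,3-dioxolan-2-yl)nona-2,6-diene
Conditions: CBr4, PPh3, CH2Cl2, −30 to 0 °C
Reagents that add atoms: carbon tetrabromide BrC(Br)(Br)Br
Why: Appel bromination converts the primary allylic alcohol by SN2 displacement of the oxyphosphonium group under near-neutral conditions, which keeps the ketal and the E geometry.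

Step 4
Reactants: 5 (S)-citramalic acid
Product: 6 dimethyl (S)-citramalate
Conditions: MeOH, H2SO4 (cat.), 50 °C
Reagents that add atoms: methanol CO
Why: Fischer esterification of both carboxyl groups prepares the diacid for hydride reduction without touching the tertiary carbinol stereocentre.

Step 5
Reactants: 6 dimethyl (S)-citramalate
Product: 7 (S)-2-methylbutane-1,2,4-triol
Conditions: LiAlH4, THF, 0 °C to reflux
Reagents that add atoms: none
Why: LiAlH4 reduction of both esters gives the triol, and the carbinol carbon (future C4) takes no part.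

Step 6
Reactants: 7 (S)-2-methylbutane-1,2,4-triol
Product: 8 (S)-2-(2,2,4-trimethyl-1,3-dioxolan-4-yl)ethanol
Conditions: 2,2-dimethoxypropane, p-TsOH (cat.), acetone, rt
Reagents that add atoms: 2,2-dimethoxypropane COC(C)(C)OC
Why: Acetonide formation under thermodynamic control selects the five-membered 1,2-dioxolane, because the alternative 1,3-dioxane would carry a syn-axial methyl pair, and leaves the remote primary hydroxyl free.

Step 7
Reactants: 8 (S)-2-(2,2,4-trimethyl-1,3-dioxolan-4-yl)ethanol
Product: 9 (S)-4-(2-iodoethyl)-2,2,4-trimethyl-1,3-dioxolane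
Conditions: I2, PPh3, imidazole, CH2Cl2, 0 °C to rt
Reagents that add atoms: iodine I-I
Why: Appel-type iodination of the primary alcohol is buffered by imidazole, so the acid-labile acetonide survives.

Step 8
Reactants: 9 (S)-4-(2-iodoethyl)-2,2,4-trimethyl-1,3-dioxolane, 4 (2E,6E)-1-bromo-2,6-dimethyl-9-(2-methyl-1,3-dioxolan-2-yl)nona-2,6-diene
Product: 11 acetonide-protected dienyl ketal, via alkylmagnesium iodide 10 (not isolated)
Conditions: 9, Mg, THF, rt; then 4, Li2CuCl4 (cat.), THF, −78 to 0 °C
Reagents that add atoms: none
Why: Copper-catalysed coupling of a primary alkyl Grignard reagent with a primary allylic bromide should take place at the α carbon (SN2) with the E alkene kept, forming C1–C2, and the Grignard reagent is stable because its oxygen is γ and cannot leave by β-elimination.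

Step 9
Reactants: 11 acetonide-protected dienyl ketal
Product: 12 (5E,9E,14S)-14,15-dihydroxy-6,10,14-trimethylpentadeca-5,9-dien-2-one
Conditions: 1 M HCl, THF, rt
Reagents that add atoms: water O
Why: Aqueous acid hydrolysis removes the acetonide and the dioxolane in one operation, and the isolated trisubstituted alkenes do not react under these mild conditions.

Step 10
Reactants: 12 (5E,9E,14S)-14,15-dihydroxy-6,10,14-trimethylpentadeca-5,9-dien-2-one
Product: 13 (2S,6E,10E)-2-hydroxy-2,6,10-trimethyl-14-oxopentadeca-6,10-dien-1-yl 4-methylbenzenesulfonate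
Conditions: TsCl, pyridine, CH2Cl2, 0 °C
Reagents that add atoms: p-toluenesulfonyl chloride Cc1ccc(cc1)S(=O)(=O)Cl
Why: Sulfonylation selects the primary hydroxyl over the tertiary one on steric grounds and leaves the C4–O bond untouched.

Step 11
Reactants: 13 (2S,6E,10E)-2-hydroxy-2,6,10-trimethyl-14-oxopentadeca-6,10-dien-1-yl 4-methylbenzenesulfonate
Product: 14 (5E,9E)-6,10-dimethyl-13-[(2S)-2-methyloxiran-2-yl]trideca-5,9-dien-2-one
Conditions: K2CO3, MeOH, 0 °C to rt
Reagents that add atoms: none
Why: Intramolecular Williamson etherification of the tertiary alkoxide onto the primary tosylate closes the oxirane at C18, so the C4 configuration from citramalic acid is carried unchanged into the (S)-oxirane.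

Step 12
Reactants: 14 (5E,9E)-6,10-dimethyl-13-[(2S)-2-methyloxiran-2-yl]trideca-5,9-dien-2-one
Product: 15 ent-8,13-epoxy-14,15-dinorlabd-12-en-18-ol (tricyclic enol ether, 18-hydroxy derivative of ent-sclareol oxide; 4S,5S,8S,9S,10R)
Conditions: MeAlCl2 (1.5 equiv), CH2Cl2 (high dilution), −78 °C; then Et3N, aqueous NaHCO3
Reagents that add atoms: none
Why: Proposed new method: MeAlCl2 activates the oxirane oxygen, the C5=C10 alkene attacks tertiary C4 from the side opposite the breaking C4–O bond (ring A, 6-endo at the alkene with the cleaved C–O bond exocyclic), C9 of the C8=C9 alkene takes the C10 cation (ring B, 6-endo), and the C13 carbonyl oxygen takes the C8 cation (dihydropyran, a six-membered oxocarbenium with C8 and C9 in the ring), after which loss of a C12 proton gives the enol ether and the oxirane oxygen is left as the C18 alkoxide. The closest known reaction types are Lewis acid promoted polycyclizations of trisubstituted epoxy polyenes, acid cyclizations of farnesylacetone-type dienones that end by carbonyl-oxygen capture to sclareol-oxide-type enol ethers, and epoxide–arene closures of 2,2-disubstituted oxiranes that leave a hydroxymethyl group on a new quaternary carbon; their union in one substrate has not been shown. C4 is set by inversion at the (S)-oxirane carbon that stems from citramalic acid, C5 and C10 by anti addition across the E C5=C10 alkene and C9 and C8 by anti addition across the E C8=C9 alkene in a chair–chair array, the carbonyl oxygen entering anti at C8 to give the equatorial C–O bond, with the absolute sense of all four relayed from C4. The step needs the chair fold at C4 that keeps the aluminium-bound C18–O arm pseudo-equatorial and the C19 methyl axial; this rests on that arm being the larger C4 substituent in an open, ion-pair-like opening, where it avoids the syn-axial contact with the C20 methyl, and the competing fold would give a separable diastereomer with an axial hydroxymethyl. The tertiary oxirane carbon, the E geometry and 1,5-spacing of the alkenes and the internal ketone suit the cascade, the 1,2-hydride shift to the aldehyde (Meinwald rearrangement) is held back by low temperature and dilution, and any exocyclic enol ether or hemiketal converges on 16 in step 13.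

Step 13
Reactants: 15 ent-8,13-epoxy-14,15-dinorlabd-12-en-18-ol
Product: 16 ent-8,18-dihydroxy-14,15-dinorlabdan-13-one (8-OH equatorial)
Conditions: 0.1 M HCl, THF–H2O, 0 °C to rt
Reagents that add atoms: water O
Why: Acid-catalysed hydration of the enol ether at C13 gives the hemiketal, which opens to the 8-hydroxy 13-ketone without touching any stereocentre.

Step 14
Reactants: 16 ent-8,18-dihydroxy-14,15-dinorlabdan-13-one, 17 triethyl phosphonoacetate
Product: 18 ethyl (13E)-8,18-dihydroxy-ent-labd-13-en-15-oate
Conditions: 17 pretreated with NaH (slightly less than 1 equiv per phosphonate), THF, 0 °C; then 16, reflux; chromatographic removal of the Z isomer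
Reagents that add atoms: none
Why: Horner–Wadsworth–Emmons olefination of the methyl ketone with the preformed sodium phosphonate, used without excess hydride so that the hydroxyl groups stay protonated, should favour the E enoate.

Step 15
Reactants: 18 ethyl (13E)-8,18-dihydroxy-ent-labd-13-en-15-oate
Product: 19 (13E)-ent-labd-13-ene-8,15,18-triol
Conditions: i-Bu2AlH (excess), CH2Cl2, −78 to 0 °C
Reagents that add atoms: none
Why: i-Bu2AlH reduces the conjugated ester by 1,2-addition to the E allylic alcohol and leaves the alkene geometry unchanged.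

Step 16
Reactants: 19 (13E)-ent-labd-13-ene-8,15,18-triol
Product: 20 (13S)-ent-labdane-8,15,18-triol
Conditions: H2 (50 atm), Ru(OAc)2[(R)-BINAP] (cat.), MeOH, 25 °C
Reagents that add atoms: none
Why: Hydroxyl-directed asymmetric hydrogenation of the E allylic alcohol with the (R)-BINAP ruthenium diacetate complex follows the sense of geraniol to (S)-citronellol and sets C13 as S under catalyst control, the remote hydroxyls being spectators.

Step 17
Reactants: 20 (13S)-ent-labdane-8,15,18-triol
Product: 21 (13S)-15-(tert-butyldimethylsilyloxy)-ent-labdane-8,18-diol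
Conditions: TBSCl (1.05 equiv), imidazole, CH2Cl2, −20 °C
Reagents that add atoms: tert-butyldimethylsilyl chloride CC(C)(C)[Si](C)(C)Cl
Why: Silylation under kinetic control selects the unhindered C15 primary hydroxyl over the neopentyl C18 hydroxyl and the tertiary C8 hydroxyl.

Step 18
Reactants: 21 (13S)-15-(tert-butyldimethylsilyloxy)-ent-labdane-8,18-diol, 22 angelic acid
Product: 24 (13S)-15-(tert-butyldimethylsilyloxy)-8-hydroxy-ent-labdan-18-yl (Z)-2-methylbut-2-enoate, via angelic 2,4,6-trichlorobenzoic anhydride 23 (not isolated)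
Conditions: 22, 2,4,6-trichlorobenzoyl chloride, Et3N, toluene, rt; then 21, toluene, 80 °C
Reagents that add atoms: none
Why: Yamaguchi esterification through the mixed anhydride, run without a nucleophilic amine catalyst, acylates the C18 primary hydroxyl while avoiding the addition–elimination path that turns angelate into tiglate, and the tertiary C8 hydroxyl is too hindered to react.

Step 19
Reactants: 24 (13S)-15-(tert-butyldimethylsilyloxy)-8-hydroxy-ent-labdan-18-yl (Z)-2-methylbut-2-enoate
Product: 25 target CNP0150844.1, (13S)-8,15-dihydroxy-ent-labdan-18-yl (Z)-2-methylbut-2-enoate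
Conditions: HF·pyridine, pyridine, THF, 0 °C to rt
Reagents that add atoms: none
Why: Fluoride desilylation with buffered HF·pyridine cleaves the primary silyl ether without hydrolysis or Z to E isomerization of the angelate and without elimination of the tertiary alcohol.

**Compound list**
1 | (E)-geranylacetone | CC(C)=CCC/C(C)=C/CCC(C)=O | starting material
2 | 2-[(3E)-4,8-dimethylnona-3,7-dien-1-yl]-2-methyl-1,3-dioxolane | CC(C)=CCC/C(C)=C/CCC1(C)OCCO1 | intermediate
3 | (2E,6E)-2,6-dimethyl-9-(2-methyl-1,3-dioxolan-2-yl)nona-2,6-dien-1-ol | OC/C(C)=C/CC/C(C)=C/CCC1(C)OCCO1 | intermediate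
4 | (2E,6E)-1-bromo-2,6-dimethyl-9-(2-methyl-1,3-dioxolan-2-yl)nona-2,6-diene | BrC/C(C)=C/CC/C(C)=C/CCC1(C)OCCO1 | intermediate
5 | (S)-citramalic acid | C[C@@](O)(C(=O)O)CC(=O)O | starting material
6 | dimethyl (S)-citramalate | C[C@@](O)(C(=O)OC)CC(=O)OC | intermediate
7 | (S)-2-methylbutane-1,2,4-triol | C[C@@](O)(CO)CCO | intermediate
8 | (S)-2-(2,2,4-trimethyl-1,3-dioxolan-4-yl)ethanol | C[C@]1(CCO)COC(C)(C)O1 | intermediate
9 | (S)-4-(2-iodoethyl)-2,2,4-trimethyl-1,3-dioxolane | C[C@]1(CCI)COC(C)(C)O1 | intermediate
10 | (S)-2-(2,2,4-trimethyl-1,3-dioxolan-4-yl)ethylmagnesium iodide | C[C@]1(CC[Mg]I)COC(C)(C)O1 | intermediate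
11 | (4S)-4-[(4E,8E)-4,8-dimethyl-11-(2-methyl-1,3-dioxolan-2-yl)undeca-4,8-dien-1-yl]-2,2,4-trimethyl-1,3-dioxolane | C[C@]1(CCC/C(C)=C/CC/C(C)=C/CCC2(C)OCCO2)COC(C)(C)O1 | intermediate
12 | (5E,9E,14S)-14,15-dihydroxy-6,10,14-trimethylpentadeca-5,9-dien-2-one | C[C@@](O)(CO)CCC/C(C)=C/CC/C(C)=C/CCC(C)=O | intermediate
13 | (2S,6E,10E)-2-hydroxy-2,6,10-trimethyl-14-oxopentadeca-6,10-dien-1-yl 4-methylbenzenesulfonate | C[C@@](O)(COS(=O)(=O)c1ccc(C)cc1)CCC/C(C)=C/CC/C(C)=C/CCC(C)=O | intermediate
14 | (5E,9E)-6,10-dimethyl-13-[(2S)-2-methyloxiran-2-yl]trideca-5,9-dien-2-one | C[C@@]1(CO1)CCC/C(C)=C/CC/C(C)=C/CCC(C)=O | intermediate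
15 | ent-8,13-epoxy-14,15-dinorlabd-12-en-18-ol | OC[C@@]1(C)CCC[C@]2(C)[C@@H]1CC[C@]3(C)OC(C)=CC[C@@H]23 | intermediate
16 | ent-8,18-dihydroxy-14,15-dinorlabdan-13-one | OC[C@@]1(C)CCC[C@]2(C)[C@@H]1CC[C@](C)(O)[C@H]2CCC(C)=O | intermediate
17 | triethyl phosphonoacetate | CCOC(=O)CP(=O)(OCC)OCC | starting material
18 | ethyl (13E)-8,18-dihydroxy-ent-labd-13-en-15-oate | OC[C@@]1(C)CCC[C@]2(C)[C@@H]1CC[C@](C)(O)[C@H]2CC/C(C)=C/C(=O)OCC | intermediate
19 | (13E)-ent-labd-13-ene-8,15,18-triol | OC[C@@]1(C)CCC[C@]2(C)[C@@H]1CC[C@](C)(O)[C@H]2CC/C(C)=C/CO | intermediate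
20 | (13S)-ent-labdane-8,15,18-triol | OC[C@@]1(C)CCC[C@]2(C)[C@@H]1CC[C@](C)(O)[C@H]2CC[C@H](C)CCO | intermediate
21 | (13S)-15-(tert-butyldimethylsilyloxy)-ent-labdane-8,18-diol | OC[C@@]1(C)CCC[C@]2(C)[C@@H]1CC[C@](C)(O)[C@H]2CC[C@H](C)CCO[Si](C)(C)C(C)(C)C | intermediate
22 | angelic acid, (Z)-2-methylbut-2-enoic acid | C/C=C(/C)C(=O)O | starting material
23 | angelic 2,4,6-trichlorobenzoic anhydride | C/C=C(/C)C(=O)OC(=O)c1c(Cl)cc(Cl)cc1Cl | intermediate
24 | (13S)-15-(tert-butyldimethylsilyloxy)-8-hydroxy-ent-labdan-18-yl (Z)-2-methylbut-2-enoate | C/C=C(/C)C(=O)OC[C@@]1(C)CCC[C@]2(C)[C@@H]1CC[C@](C)(O)[C@H]2CC[C@H](C)CCO[Si](C)(C)C(C)(C)C | intermediate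
25 | CNP0150844.1, (13S)-8,15-dihydroxy-ent-labdan-18-yl (Z)-2-methylbut-2-enoate (4S,5S,8S,9S,10R,13S) | C/C=C(/C)C(=O)OC[C@@]1(C)CCC[C@]2(C)[C@@H]1CC[C@](C)(O)[C@H]2CC[C@H](C)CCO | target

**Totals**
Total step count: 19 steps. Longest linear sequence: 16 steps (from 5 through steps 4 to 19); the geranylacetone branch adds steps 1 to 3.

**Steps most likely to fail**

Step 12 (Proposed new method). Three processes may defeat it.
- The chair fold at C4 may go the other way. The oxirane methylene is held back from the incoming alkene by the three-membered ring, so it may be the group that best tolerates the crowded axial site. The hydroxymethyl would then end axial, in the mirror-image ring system.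
- Hydride shift of the activated oxirane to the aldehyde may outrun ring closure.
- Aluminium bound to the ketone may suppress oxygen capture, so that the C8 cation loses a proton instead.

A fluoroalcohol medium (hexafluoroisopropanol with Ph4PBF4), which leaves the ketone free, would be tried first.

The fallback uses known chemistry and a different initiator: an E-configured trisubstituted oxirane at C3–C4, in which the alkene geometry, not a fold preference, fixes C18 as equatorial. The extra C3 oxygen is removed afterwards. Initiation at a trisubstituted oxirane with MeAlCl2 is the established mode for epoxy polyenes, and capture of the C8 cation by a ketone is the established end of dienone cyclizations. The fallback sets out from bromide 4 and returns at enol ether 15.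

Bromide 4 is alkylated with the lithio derivative of (E)-4-(tert-butyldimethylsilyloxy)-3-methylbut-2-enyl phenyl sulfone (n-BuLi, THF, −78 °C) to give the C2 phenyl sulfone F1. PdCl2(dppp)-catalysed reduction with LiEt3BH removes the sulfonyl group with the alkene kept in place and gives the C18 silyl ether of the farnesylacetone ketal F2. Aqueous HCl in THF cleaves the silyl ether and the ketal to the keto allylic alcohol F3. Sharpless asymmetric epoxidation (Ti(OiPr)4, D-(−)-diethyl tartrate, t-BuOOH, 4 Å sieves, CH2Cl2, −20 °C) should give the (2R,3R)-epoxy alcohol F4, the enantiomer needed for the ent series. Silylation (TBDPSCl, imidazole) gives the silyl-protected epoxy dienone F5. MeAlCl2 in CH2Cl2 at −78 °C then closes ring A, ring B and the dihydropyran; the oxirane oxygen stays on C3 as an equatorial hydroxyl and the E-CH2OSi group ends equatorial as C18, giving the 3-hydroxy enol ether F6. Barton–McCombie deoxygenation goes through the imidazolyl thiocarbonate F7 (thiocarbonyldiimidazole, DMAP; then Bu3SnH, AIBN, toluene, reflux) to the 18-silyl ether F8, and Bu4NF in THF releases 15.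

Step 14. The hindered methyl ketone is partly masked as its hemiketal and may olefinate slowly or revert to the enol ether. The C8 hydroxyl may add in conjugate fashion to the new enoate, and the E to Z preference may be modest.

The fallback replaces olefination by carbonyl addition and allylic transposition. It sets out from hydroxy ketone 16 and returns at allylic alcohol 19. Vinylmagnesium bromide (excess, THF, 0 °C) adds to the ketone to give the C13 tertiary allylic alcohol F9 as a mixture of C13 epimers, which is of no consequence. Exhaustive acetylation (AcCl, N,N-dimethylaniline, CH2Cl2) gives the triacetate F10. PdCl2(MeCN)2-catalysed [3,3] allylic acetate transposition in THF moves the acetate to C15 and should give mainly the E trisubstituted alkene F11, separated from its Z isomer. LiAlH4 in THF removes all three acetates and gives 19.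

Step 18. Acylation of the neopentyl C18 hydroxyl may be slow, and prolonged heating may isomerize the angelate to the tiglate.

The fallback builds the Z alkene on the ester instead of bringing it in. It sets out from silyl ether 21 and returns at 24. The C18 hydroxyl is esterified with 2-(diphenoxyphosphoryl)propanoic acid (DCC, DMAP, CH2Cl2), an acid with no isomerizable alkene, to give the phosphonopropanoate F12. Z-selective Horner–Wadsworth–Emmons olefination of its sodium salt (NaH, THF, −78 °C) with acetaldehyde then gives 24.

**Further compounds**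
F1 | step 12 | C2 phenyl sulfone from 4 and the silyloxy prenyl sulfone (E,E,E) | CC(C)(C)[Si](C)(C)OC/C(C)=C/C(C/C(C)=C/CC/C(C)=C/CCC1(C)OCCO1)S(=O)(=O)c1ccccc1
F2 | step 12 | C18 tert-butyldimethylsilyl ether of (E,E,E)-18-hydroxyfarnesylacetone ethylene ketal | CC(C)(C)[Si](C)(C)OC/C(C)=C/CC/C(C)=C/CC/C(C)=C/CCC1(C)OCCO1
F3 | step 12 | (5E,9E,13E)-15-hydroxy-6,10,14-trimethylpentadeca-5,9,13-trien-2-one | OC/C(C)=C/CC/C(C)=C/CC/C(C)=C/CCC(C)=O
F4 | step 12 | (2R,3R)-epoxy alcohol of F3 (oxirane at C3–C4, free C18 hydroxyl) | OC[C@@]1(C)O[C@@H]1CC/C(C)=C/CC/C(C)=C/CCC(C)=O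
F5 | step 12 | C18 tert-butyldiphenylsilyl ether of F4 | CC(C)(C)[Si](c1ccccc1)(c1ccccc1)OC[C@@]1(C)O[C@@H]1CC/C(C)=C/CC/C(C)=C/CCC(C)=O
F6 | step 12 | 3-hydroxy-18-(tert-butyldiphenylsilyloxy) tricyclic enol ether (3-OH equatorial) | CC(C)(C)[Si](c1ccccc1)(c1ccccc1)OC[C@@]1(C)[C@H](O)CC[C@]2(C)[C@@H]1CC[C@]3(C)OC(C)=CC[C@@H]23
F7 | step 12 | C3 imidazolyl thiocarbonate of F6 | CC(C)(C)[Si](c1ccccc1)(c1ccccc1)OC[C@@]1(C)[C@H](OC(=S)n4ccnc4)CC[C@]2(C)[C@@H]1CC[C@]3(C)OC(C)=CC[C@@H]23
F8 | step 12 | 18-O-tert-butyldiphenylsilyl ether of 15 | CC(C)(C)[Si](c1ccccc1)(c1ccccc1)OC[C@@]1(C)CCC[C@]2(C)[C@@H]1CC[C@]3(C)OC(C)=CC[C@@H]23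
F9 | step 14 | ent-labd-14-ene-8,13,18-triol (C13 epimers) | OC[C@@]1(C)CCC[C@]2(C)[C@@H]1CC[C@](C)(O)[C@H]2CCC(C)(O)C=C
F10 | step 14 | 8,13,18-triacetate of F9 | CC(=O)OC[C@@]1(C)CCC[C@]2(C)[C@@H]1CC[C@](C)(OC(C)=O)[C@H]2CCC(C)(OC(C)=O)C=C
F11 | step 14 | (13E)-ent-labd-13-ene-8,15,18-triyl triacetate | CC(=O)OC[C@@]1(C)CCC[C@]2(C)[C@@H]1CC[C@](C)(OC(C)=O)[C@H]2CC/C(C)=C/COC(C)=O
F12 | step 18 | C18 2-(diphenoxyphosphoryl)propanoate of 21 | CC(C(=O)OC[C@@]1(C)CCC[C@]2(C)[C@@H]1CC[C@](C)(O)[C@H]2CC[C@H](C)CCO[Si](C)(C)C(C)(C)C)P(=O)(Oc1ccccc1)Oc1ccccc1
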